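**Retrosynthetic overview**

- Last disconnection: the C5–CH2 bond of the propyl chain, made by B-alkyl Suzuki–Miyaura coupling of a 5-bromo-2,3-dihydrobenzofuran with the 9-BBN adduct of an allyl ferulate, so the ferulate ester arrives ready-made.
- The hydroxymethyl group (C9 on C3) is traced back to a methyl ester standing trans to the C2 aryl group.
- Feature on which the strategy rests: the dihydrofuran ring O1–C2–C3–C3a–C7a with C9 on C3 is a 2-arylchroman-4-one whose carbonyl carbon C4 has been pushed out of the ring as C9 while ring A moved from C4 to C3 (oxidative ring contraction).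
- The (2R)-flavanone comes from 6-bromo-8-methoxychromone and an arylboronic acid by enantioselective conjugate addition, which sets C2; C3 is then set from C2 in the contraction.
- Ring order: ring A (bought), pyranone ring (chromone), ring B attached, pyranone contracted to the dihydrofuran, ferulate arene appended by cross-coupling.

Key step: step 6

Assumption: the (S)-pyridine-oxazoline ligand is taken to deliver the aryl group to the same enone face as with cyclic enones, which corresponds to the (2R)-flavanone; if the sense proves opposite, the (R)-ligand is used.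

**Route**

Step 1
Reactants: 1 1-(2-hydroxy-3-methoxyphenyl)ethanone
Product: 2 1-(5-bromo-2-hydroxy-3-methoxyphenyl)ethanone
Conditions: NBS (1.05 equiv), MeCN, 0 °C to rt
Reagents that add atoms: N-bromosuccinimide, O=C1CCC(=O)N1Br
Why: Electrophilic aromatic bromination, in which the hydroxyl group, with both ortho positions occupied, sends bromine to its para position (C5), and ring substitution of the phenol outpaces α-bromination of the ketone.

Step 2
Reactants: 2 1-(5-bromo-2-hydroxy-3-methoxyphenyl)ethanone
Product: 4 6-bromo-8-methoxy-4H-chromen-4-one, via enaminone 3 (not isolated)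
Conditions: Me2NCH(OMe)2, toluene, 100 °C; then conc. HCl, CH2Cl2, 40 °C
Reagents that add atoms: N,N-dimethylformamide dimethyl acetal, COC(OC)N(C)C
Why: Enaminone chromone synthesis, in which the amide acetal condenses with the methyl ketone and acid then drives addition of the phenol oxygen to the β-carbon with loss of dimethylamine, closing the pyranone ring.

Step 3
Reactants: 5 2-methoxy-4-(4,4,5,5-tetramethyl-1,3,2-dioxaborolan-2-yl)phenol
Product: 6 2-methoxy-4-(4,4,5,5-tetramethyl-1,3,2-dioxaborolan-2-yl)phenyl 2,2-dimethylpropanoate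
Conditions: t-BuCOCl, Et3N, DMAP (cat.), CH2Cl2, 0 °C to rt
Reagents that add atoms: pivaloyl chloride, CC(C)(C)C(Cl)=O
Why: DMAP-catalysed O-acylation of the phenol, which leaves the pinacol boronate alone and installs the hindered, electron-poor ester that ring B needs in the key step.

Step 4
Reactants: 6 2-methoxy-4-(4,4,5,5-tetramethyl-1,3,2-dioxaborolan-2-yl)phenyl 2,2-dimethylpropanoate
Product: 7 [3-methoxy-4-(2,2-dimethylpropanoyloxy)phenyl]boronic acid
Conditions: NaIO4, NH4OAc, acetone/H2O (1:1), rt
Reagents that add atoms: water, O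
Why: Oxidative deprotection of a pinacol boronate, in which periodate cleaves the pinacol released by the hydrolysis equilibrium and so pulls it over to the free boronic acid (the species that transmetallates readily to divalent palladium), while the hindered pivalate survives the near-neutral medium.

Step 5
Reactants: 4 6-bromo-8-methoxy-4H-chromen-4-one; 7 [3-methoxy-4-(2,2-dimethylpropanoyloxy)phenyl]boronic acid
Product: 8 (2R)-6-bromo-8-methoxy-2-(3-methoxy-4-pivaloyloxyphenyl)chroman-4-one
Conditions: Pd(OCOCF3)2 (5 mol%), (S)-4-tert-butyl-2-(pyridin-2-yl)-4,5-dihydrooxazole (6 mol%), NH4PF6 (30 mol%), H2O (5 equiv), ClCH2CH2Cl, 60 °C, air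
Reagents that add atoms: none
Why: Enantioselective conjugate addition of an arylboronic acid to a chromone under cationic divalent palladium with a chiral pyridine-oxazoline ligand, in which the aryl–palladium species adds across C2=C3 on the face left open by the tert-butyl group of the ligand and so sets C2 as R, and protonolysis of the palladium enolate returns the catalyst without passing through zerovalent palladium, so the C6–Br bond is not attacked.

Step 6
Reactants: 8 (2R)-6-bromo-8-methoxy-2-(3-methoxy-4-pivaloyloxyphenyl)chroman-4-one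
Product: 12 methyl (2R,3R)-5-bromo-7-methoxy-2-(3-methoxy-4-pivaloyloxyphenyl)-2,3-dihydro-1-benzofuran-3-carboxylate, via dimethyl ketal 9 (not isolated), via methyl enol ether 10 (not isolated), via trans iodane 11 (not isolated)
Conditions: PhI(OAc)2 (1.2 equiv), conc. H2SO4 (0.5 equiv), HC(OMe)3, rt
Reagents that add atoms: trimethyl orthoformate, COC(OC)OC
Why: Acid and the orthoformate should convert ketone 8 into ketal 9 and then enol ether 10, PhI(OAc)2 attacks C3 of 10 on the face opposite the C2 aryl group, and methanol re-adds at C4 to give the trans iodane 11. The ring A carbon C4a, lying anti to the C3–I bond, then shifts from C4 to C3 with inversion as iodobenzene leaves, and the dimethoxycarbenium ion left at the old C4 gives up a methyl group to acetate and becomes the ester carbon C9. The closest known reaction type is the oxidative 1,2-aryl shift of flavanones with trivalent iodine or thallium trinitrate in trimethyl orthoformate, which gives methyl 2-aryl-2,3-dihydrobenzofuran-3-carboxylates. The five-membered ring O1–C2–C3–C3a–C7a is closed by contraction of the pyranone ring, the C3–C3a bond forming as C4a bridges C4 and C3 in a phenonium-like three-centre transition state, not by cyclisation of an open chain. C3 is controlled by the C2 stereocentre, since anti iodination followed by the invertive shift places CO2Me trans to the C2 aryl group, (2R,3R), and C2 itself is not touched. The step needs migration of ring A in preference to the 2,3-shift of ring B (isoflavone) and to elimination (flavone), and this is secured by the acyloxy group on ring B, which lowers its migratory aptitude and disfavours ionisation at C2, and by the ring oxygen ortho to C4a.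

Step 7
Reactants: 12 methyl (2R,3R)-5-bromo-7-methoxy-2-(3-methoxy-4-pivaloyloxyphenyl)-2,3-dihydro-1-benzofuran-3-carboxylate
Product: 13 4-[(2R,3S)-5-bromo-3-(hydroxymethyl)-7-methoxy-2,3-dihydro-1-benzofuran-2-yl]-2-methoxyphenol
Conditions: LiAlH4 (2.5 equiv), THF, 0 °C; aq. potassium sodium tartrate work-up
Reagents that add atoms: none
Why: Hydride reduction of esters, in which LiAlH4 takes the methyl ester to the primary alcohol at C9 and cleaves the aryl pivalate to the phenol, hydride addition at 0 °C being faster than enolisation at C3 and than attack on the aryl bromide, so both stereocentres are kept (the descriptor at C3 changes to S only through the priority rules).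

Step 8
Reactants: 13 4-[(2R,3S)-5-bromo-3-(hydroxymethyl)-7-methoxy-2,3-dihydro-1-benzofuran-2-yl]-2-methoxyphenol
Product: 14 triisopropyl{[(2R,3S)-5-bromo-7-methoxy-2-(3-methoxy-4-triisopropylsilyloxyphenyl)-2,3-dihydro-1-benzofuran-3-yl]methoxy}silane
Conditions: i-Pr3SiCl (2.5 equiv), imidazole (5 equiv), DMF, rt
Reagents that add atoms: triisopropylsilyl chloride, CC(C)[Si](Cl)(C(C)C)C(C)C
Why: Silyl ether formation on the primary alcohol and the phenol, which stops the phenoxide from opening the benzylic C2–O1 bond through a quinone methide under the basic coupling conditions, the triisopropylsilyl aryl ether being robust enough for aqueous phosphate.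

Step 9
Reactants: 15 ferulic acid; 16 allyl alcohol
Product: 17 prop-2-enyl (E)-3-(4-hydroxy-3-methoxyphenyl)prop-2-enoate
Conditions: H2SO4 (cat.), allyl alcohol as solvent, 80 °C
Reagents that add atoms: none
Why: Fischer esterification driven by the alcohol used as solvent, under which the phenol and the E alkene are unaffected.

Step 10
Reactants: 17 prop-2-enyl (E)-3-(4-hydroxy-3-methoxyphenyl)prop-2-enoate
Product: 18 prop-2-enyl (E)-3-(3-methoxy-4-triisopropylsilyloxyphenyl)prop-2-enoate
Conditions: i-Pr3SiCl (1.2 equiv), imidazole (2.5 equiv), DMF, rt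
Reagents that add atoms: triisopropylsilyl chloride, CC(C)[Si](Cl)(C(C)C)C(C)C
Why: Silylation of the phenol, which removes the only O–H that would consume 9-BBN in the hydroboration.

Step 11
Reactants: 18 prop-2-enyl (E)-3-(3-methoxy-4-triisopropylsilyloxyphenyl)prop-2-enoate; 14 triisopropyl{[(2R,3S)-5-bromo-7-methoxy-2-(3-methoxy-4-triisopropylsilyloxyphenyl)-2,3-dihydro-1-benzofuran-3-yl]methoxy}silane
Product: 20 3-[(2R,3S)-7-methoxy-2-(3-methoxy-4-triisopropylsilyloxyphenyl)-3-(triisopropylsilyloxymethyl)-2,3-dihydro-1-benzofuran-5-yl]propyl (E)-3-(3-methoxy-4-triisopropylsilyloxyphenyl)prop-2-enoate, via alkylborane 19 (not isolated)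
Conditions: 18, 9-BBN (1.1 equiv B–H), THF, 0 °C to rt; then 14, PdCl2(dppf) (5 mol%), K3PO4 (3 equiv), H2O (10 equiv), THF/DMF, 50 °C
Reagents that add atoms: none
Why: Hydroboration followed by B-alkyl Suzuki–Miyaura coupling, in which 9-BBN adds anti-Markovnikov to the terminal allyl alkene much faster than to the conjugated 1,2-disubstituted cinnamate alkene, and zerovalent palladium formed from PdCl2(dppf) inserts into C5–Br, takes the primary alkyl group from the hydroxyborate and forms the C5–CH2 bond by reductive elimination, the wide-bite-angle ligand holding back β-hydride elimination.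

Step 12
Reactants: 20 3-[(2R,3S)-7-methoxy-2-(3-methoxy-4-triisopropylsilyloxyphenyl)-3-(triisopropylsilyloxymethyl)-2,3-dihydro-1-benzofuran-5-yl]propyl (E)-3-(3-methoxy-4-triisopropylsilyloxyphenyl)prop-2-enoate
Product: 21 3-[(2R,3S)-2-(4-hydroxy-3-methoxyphenyl)-3-(hydroxymethyl)-7-methoxy-2,3-dihydro-1-benzofuran-5-yl]propyl (E)-3-(4-hydroxy-3-methoxyphenyl)prop-2-enoate
Conditions: Bu4NF (4 equiv), AcOH (4 equiv), THF, 0 °C to rt
Reagents that add atoms: none
Why: Fluoride-induced cleavage of the three silyl ethers, with acetic acid buffering the fluoride so that the cinnamate ester is not cleaved and no free phenoxide can open the C2–O1 bond, which leaves both stereocentres as set.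

**Compound list**

1 | 1-(2-hydroxy-3-methoxyphenyl)ethanone | CC(=O)c1cccc(OC)c1O | starting material
2 | 1-(5-bromo-2-hydroxy-3-methoxyphenyl)ethanone | CC(=O)c1cc(Br)cc(OC)c1O | intermediate
3 | (E)-1-(5-bromo-2-hydroxy-3-methoxyphenyl)-3-(dimethylamino)prop-2-en-1-one (formed in the flask, not isolated) | CN(C)/C=C/C(=O)c1cc(Br)cc(OC)c1O | intermediate
4 | 6-bromo-8-methoxy-4H-chromen-4-one | O=c1ccoc2c(OC)cc(Br)cc12 | intermediate
5 | 2-methoxy-4-(4,4,5,5-tetramethyl-1,3,2-dioxaborolan-2-yl)phenol | COc1cc(B2OC(C)(C)C(C)(C)O2)ccc1O | starting material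
6 | 2-methoxy-4-(4,4,5,5-tetramethyl-1,3,2-dioxaborolan-2-yl)phenyl 2,2-dimethylpropanoate | COc1cc(B2OC(C)(C)C(C)(C)O2)ccc1OC(=O)C(C)(C)C | intermediate
7 | [3-methoxy-4-(2,2-dimethylpropanoyloxy)phenyl]boronic acid | COc1cc(B(O)O)ccc1OC(=O)C(C)(C)C | intermediate
8 | (2R)-6-bromo-8-methoxy-2-(3-methoxy-4-pivaloyloxyphenyl)chroman-4-one | O=C1C[C@H](c2ccc(OC(=O)C(C)(C)C)c(OC)c2)Oc2c(OC)cc(Br)cc12 | intermediate
9 | (2R)-6-bromo-4,4,8-trimethoxy-2-(3-methoxy-4-pivaloyloxyphenyl)chromane, the dimethyl ketal of 8 (formed in the flask, not isolated) | COC1(OC)C[C@H](c2ccc(OC(=O)C(C)(C)C)c(OC)c2)Oc2c(OC)cc(Br)cc12 | intermediate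
10 | (2R)-6-bromo-4,8-dimethoxy-2-(3-methoxy-4-pivaloyloxyphenyl)-2H-chromene (formed in the flask, not isolated) | COC1=C[C@H](c2ccc(OC(=O)C(C)(C)C)c(OC)c2)Oc2c(OC)cc(Br)cc12 | intermediate
11 | (2S,3S)-3-[acetoxy(phenyl)-λ3-iodanyl]-6-bromo-4,4,8-trimethoxy-2-(3-methoxy-4-pivaloyloxyphenyl)chromane, iodine trans to the C2 aryl group (formed in the flask, not isolated) | COC1(OC)[C@@H](I(OC(C)=O)c3ccccc3)[C@H](c3ccc(OC(=O)C(C)(C)C)c(OC)c3)Oc2c(OC)cc(Br)cc12 | intermediate
12 | methyl (2R,3R)-5-bromo-7-methoxy-2-(3-methoxy-4-pivaloyloxyphenyl)-2,3-dihydro-1-benzofuran-3-carboxylate (trans) | Brc2cc(OC)c3c(c2)[C@@H](C(=O)OC)[C@H](c2ccc(OC(=O)C(C)(C)C)c(OC)c2)O3 | intermediate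
13 | 4-[(2R,3S)-5-bromo-3-(hydroxymethyl)-7-methoxy-2,3-dihydro-1-benzofuran-2-yl]-2-methoxyphenol | Brc2cc(OC)c3c(c2)[C@@H](CO)[C@H](c2ccc(O)c(OC)c2)O3 | intermediate
14 | triisopropyl{[(2R,3S)-5-bromo-7-methoxy-2-(3-methoxy-4-triisopropylsilyloxyphenyl)-2,3-dihydro-1-benzofuran-3-yl]methoxy}silane | Brc2cc(OC)c3c(c2)[C@@H](CO[Si](C(C)C)(C(C)C)C(C)C)[C@H](c2ccc(O[Si](C(C)C)(C(C)C)C(C)C)c(OC)c2)O3 | intermediate
15 | ferulic acid, (E)-3-(4-hydroxy-3-methoxyphenyl)prop-2-enoic acid | COc1cc(/C=C/C(=O)O)ccc1O | starting material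
16 | allyl alcohol, prop-2-en-1-ol | C=CCO | starting material
17 | prop-2-enyl (E)-3-(4-hydroxy-3-methoxyphenyl)prop-2-enoate | COc1cc(/C=C/C(=O)OCC=C)ccc1O | intermediate
18 | prop-2-enyl (E)-3-(3-methoxy-4-triisopropylsilyloxyphenyl)prop-2-enoate | COc1cc(/C=C/C(=O)OCC=C)ccc1O[Si](C(C)C)(C(C)C)C(C)C | intermediate
19 | 3-(9-borabicyclo[3.3.1]nonan-9-yl)propyl (E)-3-(3-methoxy-4-triisopropylsilyloxyphenyl)prop-2-enoate (formed in the flask, not isolated) | COc1cc(/C=C/C(=O)OCCCB2C3CCCC2CCC3)ccc1O[Si](C(C)C)(C(C)C)C(C)C | intermediate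
20 | 3-[(2R,3S)-7-methoxy-2-(3-methoxy-4-triisopropylsilyloxyphenyl)-3-(triisopropylsilyloxymethyl)-2,3-dihydro-1-benzofuran-5-yl]propyl (E)-3-(3-methoxy-4-triisopropylsilyloxyphenyl)prop-2-enoate | COc1cc(/C=C/C(=O)OCCCc2cc(OC)c3c(c2)[C@@H](CO[Si](C(C)C)(C(C)C)C(C)C)[C@H](c2ccc(O[Si](C(C)C)(C(C)C)C(C)C)c(OC)c2)O3)ccc1O[Si](C(C)C)(C(C)C)C(C)C | intermediate
21 | 3-[(2R,3S)-2-(4-hydroxy-3-methoxyphenyl)-3-(hydroxymethyl)-7-methoxy-2,3-dihydro-1-benzofuran-5-yl]propyl (E)-3-(4-hydroxy-3-methoxyphenyl)prop-2-enoate | COc1cc(/C=C/C(=O)OCCCc2cc(OC)c3c(c2)[C@@H](CO)[C@H](c2ccc(O)c(OC)c2)O3)ccc1O | target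

**Step count**

Total: 12 steps. Longest linear sequence: 8 steps (steps 1, 2, 5, 6, 7, 8, 11, 12).

**Steps most likely to fail**

Step 6 (key step). After iodination at C3 the shift may be taken by ring B (2,3-aryl shift), or the iodane may simply eliminate, so that isoflavone and flavone form at the expense of ring contraction. Prolonged acid may also ionise the benzylic C2–O1 bond and erode the configuration at C2. The fallback sets out from 8 and returns at 12, and runs the same C4-to-C3 shift of ring A as a Wolff rearrangement. Ketone 8 is deprotonated with LiN(SiMe3)2 in THF at −78 °C (kept cold to avoid ring opening of the enolate) and acylated with 2,2,2-trifluoroethyl trifluoroacetate to the 3-trifluoroacetyl flavanone F1. Detrifluoroacetylating diazo transfer with methanesulfonyl azide and Et3N in MeCN should give the 3-diazoflavanone F2. Irradiation through Pyrex in methanol expels dinitrogen, ring A migrates to the carbene carbon and methanol traps the ketene, which should give ester 12 together with its cis C3 epimer F3. DBU in toluene then equilibrates F3 to the trans ester 12.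

Step 5. Transmetallation of the ester-bearing boronic acid may be slow and protodeboronation may compete, or the facial discrimination on the 8-methoxy-substituted chromone may be insufficient, and later steps cannot raise the enantiomeric purity. The fallback sets out from 4 and 7 and returns at 8, and obtains the configuration by resolution instead of catalyst control. The addition is run with the achiral, more active system Pd(OCOCF3)2/2,2'-bipyridine in aqueous acetic acid to give the racemic flavanone F4. Preparative chromatography on a chiral stationary phase then separates the enantiomers: the (2R) enantiomer is 8, and the (2S) enantiomer can be racemised with catalytic DBU (ring opening to the 2'-hydroxychalcone and reclosure) and separated again.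

Step 11. Conjugate reduction of the cinnamate may compete during hydroboration, the aqueous base may hydrolyse the cinnamate ester or strip aryl silyl groups, and oxidative addition at the electron-rich C5–Br bond may be slow enough for protodeboronation and β-hydride elimination to take over. The fallback sets out from 14 and returns at 20, building the chain first and the ester bond last. Suzuki–Miyaura allylation of 14 with allylboronic acid pinacol ester (PdCl2(dppf), CsF, THF, 70 °C) should give the 5-allyl compound F5. Hydroboration with 9-BBN gives the alkylborane F6, which NaBO3·4H2O oxidises to the primary alcohol F7. The O-silylferulic acid F8, made from 18 by deallylation with Pd(PPh3)4 and morpholine, is then joined to F7 by Steglich esterification (EDC·HCl, DMAP, CH2Cl2) to give 20.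

**Further compounds**

F1 | step 6 | (2R)-6-bromo-8-methoxy-2-(3-methoxy-4-pivaloyloxyphenyl)-3-(trifluoroacetyl)chroman-4-one, C3 epimers and enol form | O=C1C(C(=O)C(F)(F)F)[C@H](c2ccc(OC(=O)C(C)(C)C)c(OC)c2)Oc2c(OC)cc(Br)cc12
F2 | step 6 | (2S)-6-bromo-3-diazo-8-methoxy-2-(3-methoxy-4-pivaloyloxyphenyl)chroman-4-one, same spatial arrangement at C2 as in 8 | O=C1C(=[N+]=[N-])[C@H](c2ccc(OC(=O)C(C)(C)C)c(OC)c2)Oc2c(OC)cc(Br)cc12
F3 | step 6 | methyl (2R,3S)-5-bromo-7-methoxy-2-(3-methoxy-4-pivaloyloxyphenyl)-2,3-dihydro-1-benzofuran-3-carboxylate (cis) | Brc2cc(OC)c3c(c2)[C@H](C(=O)OC)[C@H](c2ccc(OC(=O)C(C)(C)C)c(OC)c2)O3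
F4 | step 5 | racemic 6-bromo-8-methoxy-2-(3-methoxy-4-pivaloyloxyphenyl)chroman-4-one | O=C1CC(c2ccc(OC(=O)C(C)(C)C)c(OC)c2)Oc2c(OC)cc(Br)cc12
F5 | step 11 | triisopropyl{[(2R,3S)-7-methoxy-2-(3-methoxy-4-triisopropylsilyloxyphenyl)-5-(prop-2-enyl)-2,3-dihydro-1-benzofuran-3-yl]methoxy}silane | C=CCc2cc(OC)c3c(c2)[C@@H](CO[Si](C(C)C)(C(C)C)C(C)C)[C@H](c2ccc(O[Si](C(C)C)(C(C)C)C(C)C)c(OC)c2)O3
F6 | step 11 | 9-{3-[(2R,3S)-7-methoxy-2-(3-methoxy-4-triisopropylsilyloxyphenyl)-3-(triisopropylsilyloxymethyl)-2,3-dihydro-1-benzofuran-5-yl]propyl}-9-borabicyclo[3.3.1]nonane | B1(CCCc2cc(OC)c3c(c2)[C@@H](CO[Si](C(C)C)(C(C)C)C(C)C)[C@H](c2ccc(O[Si](C(C)C)(C(C)C)C(C)C)c(OC)c2)O3)C2CCCC1CCC2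
F7 | step 11 | 3-[(2R,3S)-7-methoxy-2-(3-methoxy-4-triisopropylsilyloxyphenyl)-3-(triisopropylsilyloxymethyl)-2,3-dihydro-1-benzofuran-5-yl]propan-1-ol | OCCCc2cc(OC)c3c(c2)[C@@H](CO[Si](C(C)C)(C(C)C)C(C)C)[C@H](c2ccc(O[Si](C(C)C)(C(C)C)C(C)C)c(OC)c2)O3
F8 | step 11 | (E)-3-(3-methoxy-4-triisopropylsilyloxyphenyl)prop-2-enoic acid | COc1cc(/C=C/C(=O)O)ccc1O[Si](C(C)C)(C(C)C)C(C)C
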